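The constants of the four steps are unknown, but one ratio of rates can be read from the runs.

| setting | Friday's | Saturday's | flask |
|---|---|---|---|
| Z | 1.1 M | 0.55 M | 1.1 M |
| J | 200 mM (held) | 200 mM (held) | 200 mM (held) |
| remark | the very flask that is asked about, followed so far | run made earlier |  |
| time |  |  | 1.0 h |
- Friday's (time / min: Z / %, E / %, G / %): 2.00: 77.3, 1.4, 0.9; 4.00: 64.0, 4.4, 0.2; 6.00: 52.0, 5.6, 1.1; 8.00: 44.4, 5.4, 1.5; 10.0: 38.4, 6.2, 4.0
- Saturday's (time / min: Z / %, E / %, G / %): 2.00: 86.5, 1.1, 0.4; 6.00: 67.1, 4.7, 1.2; 12.0: 48.0, 7.3, 5.5; 15.0: 41.9, 7.8, 7.6; 25.0: 27.6, 7.3, 13.7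

(each reading ± 0.5 percentage points)
- percentages count the Z that a species holds: one L counts as two
- at the start none of Q is dissolved
- the numbers in the tables scatter with a standard deviation of 0.5 percentage points
- steps thought possible: J <-> Q; Z + Q -> E; E -> G; 2 Z -> L
- the reaction counts as stopped when no species that holds the Z changes by six tenths of a point or more over the second half of the time
- the state of affairs at 1.0 h: stopped, and by what, or still going (all of Z has reacted / forward and back rates have come level / it is still moving)
- share of the Z used up at 1.0 h
- E at 1.0 h, in percent of the Z charged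
- G at 1.0 h, in percent of the Z charged

Z leaves by two branches: to L at a rate in [Z] squared, and through E to G at a rate in [Z][Q]. With [Q] taken as steady and alike in both runs, the Z going to L per Z going to E plus G is proportional to [Z]. Replacing the falling curve by its mean gives, over a stretch:

E plus G gained = Z lost / (1 + σ · mean [Z])

Saturday's run from 12.0 min to 25.0 min lost 20 percentage points of Z and gained 8.2 points of E plus G, a share of 0.402 at mean [Z] 0.208 M.

The reckoning for Friday's flask after 10.0 min takes 3 inputs: the E plus G already read, the Z left at the asked time, and the share. The E plus G already read enters point for point. A straight line in 1/[Z] through Friday's first and last readings puts Z at 9.26% at the asked time, and a Z of half that figure adds 2.4 points to the reckoned E plus G. The share rests on a gain read from 4 readings, each scattering by 0.5 points, so that gain carries about 1 point.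

σ = (1/share − 1) / mean [Z] = 7.16 M⁻¹

This σ, the selectivity factor, is the Z going to L per Z going to E plus G, per molar of Z. Friday's remaining stretch has mean [Z] 0.262 M, so my own reckoning gives E plus G of 20.3%.

The forecast, which differs from this, says it is still moving, with 94.5% used, E 1.8% and G 22%: “Z still falls by about half”.

The flask gives it is still moving, with 93.9% used, E 2.04% and G 19.8%.

    J ⇌ Q, rate k1*(csat - [Q]) (kL = 0.0340 s⁻¹)
    Z + Q → E (k = 0.00140 M⁻¹ s⁻¹)
    E → G (k = 0.00130 s⁻¹)
    2 Z → L (k = 0.00100 M⁻¹ s⁻¹)

With the 6.1% of Z left in the flask at 1.00 h, σ gives 21.9% of E plus G, and the flask holds 21.8%. The neighbour charged with 0.28 M of Z has used 83.8% of its charge at 1.00 h; its mean [Z] of 0.163 M and σ put 38.7% of that charge into E plus G. That neighbour holds E 4.89% and G 35.4%, together 40.3%.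

The data are simulated from invented constants.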